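**Retrosynthetic overview**

1. Locants: the bicycle is numbered as a cis-fused hexahydronaphthalene. Ring B is C1(Me2)–C2(side chain)=C3(Me)–C4H2–C4a–C8a and ring A is C4a–C5H=C6(Me)–C7H2–C8H2–C8a. The peroxide is a 1,2-dioxane with C3 = CH and C6 = C(Me).
2. Last disconnections: CO2H comes from CH2OH. The CH2–CH2 bridge comes from a Wittig union (then diimide) of a bicyclic allylic phosphonium salt with a formyl-1,2-dioxane.
3. Dioxane ring (built apart, with no alkene present): both C–O bonds are made by invertive substitution with H2O2. The first is at the tertiary carbon of an enantiopure 2,2-disubstituted epoxide. The second is a 6-exo closure onto a secondary mesylate whose two centres come from a syn-aldol.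
4. Bicycle: ring B is bought as β-cyclocitral. Ring A is closed onto it by a silicon-tethered intramolecular Diels–Alder reaction that forms C8–C8a and C4a–C5 together with a temporary oxasilolane ring. Protodesilylation then moves C6=C7 to C5=C6 and the C4 oxygen is removed. Ring order: B, then A (plus the temporary Si ring), with the dioxane made in parallel.
5. Enabling feature: C4 is the one CH2 of ring B that is allylic to the tetrasubstituted C2=C3 alkene, so an oxygen can be put in, set by CBS reduction and taken out again. C4 is also bonded to C4a and is 1,3 to C5, so a C4–O–SiMe2–C5 bridge delivers the diene to one face of a C4a=C8a alkene. The C5–Si bond is then the allylsilane that moves the ring A alkene to the position a Diels–Alder reaction cannot reach directly. The C1 gem-dimethyl group keeps the cyclohexadiene from aromatising.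

Key step: step 10

Remark: 34 is drawn as its E isomer and 14 with the C5 (C–Si) configuration of exo folding; neither element matters, because the alkene is saturated in step 25 and the C–Si centre is erased in step 11.

**Steps 1–3: the diene**

Step 1
Reactants: 1 prop-2-yn-1-ol
Product: 2 (2E)-3-iodo-2-methylprop-2-en-1-ol
Conditions: AlMe3 (3 equiv), Cp2ZrCl2 (0.25 equiv), CH2Cl2, 0 °C → rt; I2, THF, −30 °C; aq. K2CO3
Reagents that add atoms: trimethylaluminium C[Al](C)C; iodine II
Why: Negishi carboalumination (Zr-catalysed syn-methylalumination of the terminal alkyne) followed by iodinolysis with retention should give the E-vinyl iodide with CH3 on the internal carbon.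

Step 2
Reactants: 2 (2E)-3-iodo-2-methylprop-2-en-1-ol
Product: 3 (2E)-3-iodo-2-methylprop-2-enal
Conditions: MnO2, CH2Cl2, rt
Reagents that add atoms: none
Why: Allylic alcohol oxidation on MnO2 is selective for the activated carbinol and leaves the vinyl iodide and the alkene geometry unchanged.

Step 3
Reactants: 3 (2E)-3-iodo-2-methylprop-2-enal
Product: 4 (1E)-1-iodo-2-methylbuta-1,3-diene
Conditions: MePPh3Br, n-BuLi, THF, −78 → 0 °C; used as an ethereal solution
Reagents that add atoms: methyltriphenylphosphonium bromide C[P+](c1ccccc1)(c1ccccc1)c1ccccc1.[Br-]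
Why: Wittig methylenation with the unstabilised ylide builds the terminal vinyl group and keeps the E-iodoalkene, so that iodine sits on the outer position of the s-cis diene.

**Steps 4–9: ring B dienol and tether**

Step 4
Reactants: 5 β-cyclocitral (2,6,6-trimethylcyclohex-1-ene-1-carbaldehyde)
Product: 6 β-cyclogeraniol
Conditions: NaBH4, MeOH, 0 °C
Reagents that add atoms: none
Why: Borohydride 1,2-reduction of the hindered conjugated aldehyde gives the primary allylic alcohol whose carbon later becomes the ring-side CH2 of the bridge.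

Step 5
Reactants: 6 β-cyclogeraniol
Product: 7 β-cyclogeranyl pivalate
Conditions: PivCl, Et3N, DMAP (cat.), CH2Cl2, 0 °C → rt
Reagents that add atoms: pivaloyl chloride CC(C)(C)C(=O)Cl
Why: DMAP-catalysed acylation installs an ester that should survive radical oxidation, IBX, borane, 185 °C and acid, and that is removed reductively in step 12.

Step 6
Reactants: 7 β-cyclogeranyl pivalate
Product: 8 (2,6,6-trimethyl-3-oxocyclohex-1-en-1-yl)methyl pivalate
Conditions: t-BuOOH (decane), Mn(OAc)3·2H2O (cat.), 3 Å MS, EtOAc, rt
Reagents that add atoms: tert-butyl hydroperoxide CC(C)(C)OO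
Why: Metal-catalysed allylic C–H oxidation attacks the only allylic ring methylene (future C4) in preference to the CH3 group and the deactivated CH2OPiv group, and gives the enone.

Step 7
Reactants: 8 (2,6,6-trimethyl-3-oxocyclohex-1-en-1-yl)methyl pivalate
Product: 9 (2,6,6-trimethyl-3-oxocyclohexa-1,4-dien-1-yl)methyl pivalate
Conditions: IBX, DMSO–PhF, 80 °C
Reagents that add atoms: none
Why: IBX dehydrogenation of the ketone through its cross-conjugated enol introduces the future C4a=C8a alkene, and the quaternary carbon prevents tautomerisation to a phenol.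

Step 8
Reactants: 9 (2,6,6-trimethyl-3-oxocyclohexa-1,4-dien-1-yl)methyl pivalate
Product: 10 [(3R)-3-hydroxy-2,6,6-trimethylcyclohexa-1,4-dien-1-yl]methyl pivalate
Conditions: (S)-2-methyl-CBS-oxazaborolidine (cat.), BH3·SMe2, THF, −30 °C; MeOH; base-washed work-up
Reagents that add atoms: none
Why: Corey–Bakshi–Shibata reduction tells the methyl-bearing alkene flank of the carbonyl from the unsubstituted one, so the (S)-catalyst should give the (R)-carbinol, the single centre from which both ring-fusion centres are later derived.

Step 9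
Reactants: 4 (1E)-1-iodo-2-methylbuta-1,3-diene; 10 [(3R)-3-hydroxy-2,6,6-trimethylcyclohexa-1,4-dien-1-yl]methyl pivalate
Product: 13 dimethyl[(1E)-2-methylbuta-1,3-dienyl]silyl ether of 10, via dienyllithium 11 (not isolated), via dienylchlorosilane 12 (not isolated)
Conditions: 4, t-BuLi (2 equiv), Et2O, −78 °C; into Me2SiCl2 (5 equiv), −78 °C → rt; excess silane evaporated; 10, Et3N, DMAP (cat.), CH2Cl2, 0 °C
Reagents that add atoms: dichlorodimethylsilane C[Si](C)(Cl)Cl
Why: Iodine–lithium exchange with retention of geometry, monosubstitution of excess Me2SiCl2 and base-mediated O-silylation assemble the temporary silicon tether without exposing the acid-labile dienol to acid.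

**Steps 10–13: key step and bicyclic phosphonium salt**

Step 10
Reactants: 13 dimethyl[(1E)-2-methylbuta-1,3-dienyl]silyl ether of 10
Product: 14 tricyclic allylsilane (cis-fused 1,4,4a,5,8,8a-hexahydronaphthalene with C6=C7 alkene; C4–O and C5 bridged by SiMe2; the hydrogens at C4a and C8a cis to each other and anti to the C4 oxygen)
Conditions: PhMe (5 mM), BHT (cat.), base-washed sealed tube, 185 °C
Reagents that add atoms: none
Why: Concerted, suprafacial thermal [4+2] cycloaddition of the (E)-1-silyl-2-methylbutadiene onto the disubstituted C4a=C8a alkene of ring B; the closest known type is the temporary-silicon-tethered (type 1) intramolecular Diels–Alder reaction of silyl ethers with unactivated dienophiles. Ring A (six-membered carbocycle) is closed by simultaneous formation of C8–C8a and C4a–C5, and the five-membered 1,2-oxasilolane (C4–O–Si–C5–C4a) is closed by the same C4a–C5 bond as the three-atom tether folds. C4a and C8a become cis because both bonds are made on one face of a ring-locked Z-alkene, and that face is the one carrying the C4–O–Si tether, so the CBS-set C4 carbinol fixes the absolute configuration of both ring-fusion centres. C5 (C–Si) is set by the exo folding that keeps the diene away from the C1 gem-dimethyl group, and it is erased in step 11. Site selectivity (C4a=C8a rather than the tetrasubstituted C2=C3 alkene, which is equally near the tether) rests on substitution, and the regiochemistry (CH2 terminus to C8a next to quaternary C1, silyl-bearing terminus to C4a) is enforced by the tether length. The gem-dimethyl group blocks aromatisation, and base-washed glass with BHT should suppress ionisation of the bis-allylic silyl ether and polymerisation of the diene.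

Step 11
Reactants: 14 tricyclic allylsilane
Product: 15 [(4R,4aR,8aS)-4-hydroxy-1,1,3,6-tetramethyl-1,4,4a,7,8,8a-hexahydronaphthalen-2-yl]methyl pivalate
Conditions: CF3CO2H (3 equiv), CH2Cl2, −20 °C; then K2CO3, MeOH–H2O, rt
Reagents that add atoms: none
Why: Protodesilylation of the allylsilane (SE2′): protonation at C7 gives the tertiary β-silyl cation at C6, loss of silicon places the alkene at C5=C6, and basic solvolysis of the remaining Si–O bond frees the C4 alcohol.

Step 12
Reactants: 15 [(4R,4aR,8aS)-4-hydroxy-1,1,3,6-tetramethyl-1,4,4a,7,8,8a-hexahydronaphthalen-2-yl]methyl pivalate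
Product: 17 [(4aR,8aS)-1,1,3,6-tetramethyl-1,4,4a,7,8,8a-hexahydronaphthalen-2-yl]methanol, via allylic mesylate 16 (not isolated)
Conditions: MsCl, Et3N, THF, −40 °C; then LiBHEt3 (excess), −40 °C → rt
Reagents that add atoms: none
Why: Mesylation followed by SN2 hydride displacement removes the C4 oxygen without allylic shift because the SN2′ terminus C2 is fully substituted, and the same hydride cleaves the pivalate.

Step 13
Reactants: 17 [(4aR,8aS)-1,1,3,6-tetramethyl-1,4,4a,7,8,8a-hexahydronaphthalen-2-yl]methanol
Product: 18 {[(4aR,8aS)-1,1,3,6-tetramethyl-1,4,4a,7,8,8a-hexahydronaphthalen-2-yl]methyl}triphenylphosphonium bromide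
Conditions: PPh3·HBr, MeOH, rt
Reagents that add atoms: triphenylphosphine hydrobromide [Br-].c1ccc(cc1)[PH+](c1ccccc1)c1ccccc1
Why: Phosphonium salt formation from an allylic alcohol under HBr runs through the allyl cation, which PPh3 captures at its unhindered primary terminus, so the tetrasubstituted alkene stays in place.

**Steps 14–23: the dioxane aldehyde**

Step 14
Reactants: 19 (S)-2-methylglycidol
Product: 20 [(2R)-2-methyloxiran-2-yl]methyl 4-methylbenzenesulfonate
Conditions: TsCl, Et3N, DMAP (cat.), CH2Cl2, 0 °C
Reagents that add atoms: 4-toluenesulfonyl chloride Cc1ccc(cc1)S(=O)(=O)Cl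
Why: Sulfonylation of the primary alcohol does not touch the quaternary stereocentre (the descriptor changes only through the priority rules).

Step 15
Reactants: 20 [(2R)-2-methyloxiran-2-yl]methyl 4-methylbenzenesulfonate
Product: 22 (2R)-2-(but-3-en-1-yl)-2-methyloxirane, via hydroxy tosylate 21 (not isolated)
Conditions: allylMgBr, CuI (cat.), THF, −40 °C; then 2 M aq. NaOH, rt
Reagents that add atoms: allylmagnesium bromide C=CC[Mg]Br
Why: Copper-catalysed Grignard opening of the epoxide at its CH2 terminus (the neopentyl tosylate reacts far more slowly) and Williamson-type closure of the tertiary alkoxide onto the tosylate relocate the oxirane while the C–O bond at the stereocentre is never broken.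

Step 16
Reactants: 22 (2R)-2-(but-3-en-1-yl)-2-methyloxirane
Product: 23 3-[(2R)-2-methyloxiran-2-yl]propanal
Conditions: O3, CH2Cl2, −78 °C; Me2S
Reagents that add atoms: ozone [O-][O+]=O
Why: Ozonolysis with reductive work-up cleaves the only alkene to the aldehyde and leaves the epoxide intact.

Step 17
Reactants: 23 3-[(2R)-2-methyloxiran-2-yl]propanal; 24 (4R)-4-benzyl-3-propanoyl-1,3-oxazolidin-2-one
Product: 26 (4R)-4-benzyl-3-{(2R,3S)-3-hydroxy-2-methyl-5-[(2R)-2-methyloxiran-2-yl]pentanoyl}-1,3-oxazolidin-2-one, via boron enolate 25 (not isolated)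
Conditions: 24, Bu2BOTf, Et3N, CH2Cl2, −78 → 0 °C; 23, −78 → 0 °C; pH 7 buffer, MeOH, H2O2, 0 °C
Reagents that add atoms: none
Why: Evans syn-aldol through the Z-boron enolate and a Zimmerman–Traxler chair; the (R)-benzyl auxiliary sets the methyl-bearing centre in its final sense and the carbinol in the sense opposite to the target, as needed for the invertive closure in step 22.

Step 18
Reactants: 26 aldol adduct
Product: 27 (2S,3S)-2-methyl-5-[(2R)-2-methyloxiran-2-yl]pentane-1,3-diol
Conditions: LiBH4, MeOH (1 equiv), Et2O, 0 °C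
Reagents that add atoms: none
Why: Reductive removal of the auxiliary takes the acyl group to the alcohol level, so no acidic hydrogen remains next to the future leaving group and an E1cB pathway is excluded.

Step 19
Reactants: 27 (2S,3S)-2-methyl-5-[(2R)-2-methyloxiran-2-yl]pentane-1,3-diol
Product: 28 (2S,3S)-1-(tert-butyldiphenylsilyloxy)-2-methyl-5-[(2R)-2-methyloxiran-2-yl]pentan-3-ol
Conditions: TBDPSCl, imidazole, CH2Cl2, 0 °C
Reagents that add atoms: tert-butyl(chloro)diphenylsilane CC(C)(C)[Si](Cl)(c1ccccc1)c1ccccc1
Why: Sterically controlled silylation takes the primary alcohol only, and this silyl group should tolerate the heteropoly acid of step 21.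

Step 20
Reactants: 28 (2S,3S)-1-(tert-butyldiphenylsilyloxy)-2-methyl-5-[(2R)-2-methyloxiran-2-yl]pentan-3-ol
Product: 29 the corresponding (3S)-methanesulfonate
Conditions: MsCl, Et3N, CH2Cl2, −20 °C
Reagents that add atoms: methanesulfonyl chloride CS(=O)(=O)Cl
Why: O-Sulfonylation proceeds with retention and removes the free hydroxyl group that could otherwise open the epoxide to a tetrahydrofuran.

Step 21
Reactants: 29 epoxy mesylate
Product: 30 (3S,6S)-6-hydroperoxy-7-hydroxy-2,6-dimethyl-1-silyloxyheptan-3-yl mesylate (tertiary hydroperoxide, primary alcohol)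
Conditions: anhydrous H2O2 in Et2O (excess), H3PMo12O40 (cat.), rt
Reagents that add atoms: hydrogen peroxide OO
Why: Acid-catalysed perhydrolysis of a 2,2-disubstituted oxirane is a borderline SN2 opening in which H2O2 attacks the tertiary carbon anti to the departing oxygen, so inversion sets the quaternary peroxide carbon.

Step 22
Reactants: 30 hydroperoxy mesylate
Product: 31 [(3S,6R)-6-{(2S)-1-(tert-butyldiphenylsilyloxy)propan-2-yl}-3-methyl-1,2-dioxan-3-yl]methanol
Conditions: Cs2CO3, DMF, 0 °C → rt
Reagents that add atoms: none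
Why: Intramolecular 6-exo-tet displacement of the secondary mesylate by the more acidic and more nucleophilic hydroperoxide oxygen closes the dioxane with inversion and sets the CH–O centre, the weak base keeping alkoxide-driven fragmentation down.

Step 23
Reactants: 31 dioxanyl methanol
Product: 32 (3S,6R)-6-{(2S)-1-(tert-butyldiphenylsilyloxy)propan-2-yl}-3-methyl-1,2-dioxane-3-carbaldehyde
Conditions: Dess–Martin periodinane, CH2Cl2, 0 °C → rt
Reagents that add atoms: none
Why: Dess–Martin oxidation is neutral and peroxide-tolerant, and the aldehyde has no α-hydrogen and so cannot epimerise.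

**Steps 24–27: union and endgame**

Step 24
Reactants: 18 bicyclic phosphonium bromide; 32 dioxane carbaldehyde
Product: 34 bicyclic dienyl dioxane (C2–CH=CH–dioxane; stereocentres as in 37), via phosphorus ylide 33 (not isolated)
Conditions: 18, n-BuLi, THF, −78 → 0 °C; 32, −78 °C → rt
Reagents that add atoms: none
Why: Wittig olefination of the preformed allylic ylide with a non-enolisable aldehyde joins the two halves at low temperature, with no free base left to attack the peroxide.

Step 25
Reactants: 34 bicyclic dienyl dioxane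
Product: 35 silyl ether of the saturated-bridge alcohol (stereocentres as in 37)
Conditions: KO2CN=NCO2K, AcOH, MeOH–CH2Cl2, 0 °C → rt, in portions
Reagents that add atoms: none
Why: Diimide reduction (concerted syn transfer of H2) follows the degree of alkene substitution, so the disubstituted diene terminus should react before the tri- and tetrasubstituted ring alkenes, and the O–O bond is not touched.

Step 26
Reactants: 35 silyl ether
Product: 36 (2S)-2-[(3R,6R)-6-methyl-6-{2-[(4aR,8aS)-1,1,3,6-tetramethyl-1,4,4a,7,8,8a-hexahydronaphthalen-2-yl]ethyl}-1,2-dioxan-3-yl]propan-1-ol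
Conditions: TBAF buffered with AcOH, THF, rt
Reagents that add atoms: none
Why: Fluoride desilylation is buffered so that no base strong enough for a Kornblum–DeLaMare fragmentation of the dioxane is present.

Step 27
Reactants: 36 primary alcohol
Product: 37 (2R)-2-[(3R,6R)-6-methyl-6-{2-[(4aR,8aS)-1,1,3,6-tetramethyl-1,4,4a,7,8,8a-hexahydronaphthalen-2-yl]ethyl}-1,2-dioxan-3-yl]propanoic acid (target)
Conditions: TEMPO (cat.), PhI(OAc)2, MeCN–H2O, rt
Reagents that add atoms: water O
Why: Oxoammonium (TEMPO/PhI(OAc)2) oxidation through the aldehyde hydrate gives the acid under near-neutral conditions that should spare the alkenes, the peroxide and the adjacent methyl-bearing centre.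

**Compound list**

1 | prop-2-yn-1-ol | C#CCO | starting material
2 | (2E)-3-iodo-2-methylprop-2-en-1-ol | OC/C(C)=C/I | intermediate
3 | (2E)-3-iodo-2-methylprop-2-enal | O=C/C(C)=C/I | intermediate
4 | (1E)-1-iodo-2-methylbuta-1,3-diene | C=C/C(C)=C/I | intermediate
5 | β-cyclocitral | CC1=C(C=O)C(C)(C)CCC1 | starting material
6 | β-cyclogeraniol | CC1=C(CO)C(C)(C)CCC1 | intermediate
7 | β-cyclogeranyl pivalate | CC1=C(COC(=O)C(C)(C)C)C(C)(C)CCC1 | intermediate
8 | (2,6,6-trimethyl-3-oxocyclohex-1-en-1-yl)methyl pivalate | CC1=C(COC(=O)C(C)(C)C)C(C)(C)CCC1=O | intermediate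
9 | (2,6,6-trimethyl-3-oxocyclohexa-1,4-dien-1-yl)methyl pivalate | CC1=C(COC(=O)C(C)(C)C)C(C)(C)C=CC1=O | intermediate
10 | [(3R)-3-hydroxy-2,6,6-trimethylcyclohexa-1,4-dien-1-yl]methyl pivalate | O[C@@H]1C=CC(C)(C)C(COC(=O)C(C)(C)C)=C1C | intermediate
11 | [(1E)-2-methylbuta-1,3-dien-1-yl]lithium | [Li]/C=C(C)/C=C | intermediate
12 | chloro(dimethyl)[(1E)-2-methylbuta-1,3-dien-1-yl]silane | C[Si](C)(Cl)/C=C(C)/C=C | intermediate
13 | dimethyl[(1E)-2-methylbuta-1,3-dienyl]silyl ether of 10 | C=C/C(C)=C/[Si](C)(C)O[C@@H]1C=CC(C)(C)C(COC(=O)C(C)(C)C)=C1C | intermediate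
14 | tricyclic allylsilane (oxasilolane-bridged cis-hexahydronaphthalene, C6=C7) | C[Si]1(C)O[C@H]2C(C)=C(COC(=O)C(C)(C)C)C(C)(C)[C@H]3CC=C(C)[C@H]1[C@@H]23 | intermediate
15 | [(4R,4aR,8aS)-4-hydroxy-1,1,3,6-tetramethyl-1,4,4a,7,8,8a-hexahydronaphthalen-2-yl]methyl pivalate | CC1=C[C@H]2[C@@H](O)C(C)=C(COC(=O)C(C)(C)C)C(C)(C)[C@H]2CC1 | intermediate
16 | C4 methanesulfonate of 15 | CC1=C[C@H]2[C@@H](OS(C)(=O)=O)C(C)=C(COC(=O)C(C)(C)C)C(C)(C)[C@H]2CC1 | intermediate
17 | [(4aR,8aS)-1,1,3,6-tetramethyl-1,4,4a,7,8,8a-hexahydronaphthalen-2-yl]methanol | CC1=C[C@H]2CC(C)=C(CO)C(C)(C)[C@H]2CC1 | intermediate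
18 | bicyclic allylic triphenylphosphonium bromide | CC1=C[C@H]2CC(C)=C(C[P+](c3ccccc3)(c3ccccc3)c3ccccc3)C(C)(C)[C@H]2CC1.[Br-] | intermediate
19 | (S)-2-methylglycidol | C1O[C@@]1(C)CO | starting material
20 | [(2R)-2-methyloxiran-2-yl]methyl 4-methylbenzenesulfonate | C1O[C@@]1(C)COS(=O)(=O)c1ccc(C)cc1 | intermediate
21 | (2R)-2-hydroxy-2-methylhex-5-en-1-yl 4-methylbenzenesulfonate | C=CCC[C@@](C)(O)COS(=O)(=O)c1ccc(C)cc1 | intermediate
22 | (2R)-2-(but-3-en-1-yl)-2-methyloxirane | C=CCC[C@]1(C)CO1 | intermediate
23 | 3-[(2R)-2-methyloxiran-2-yl]propanal | O=CCC[C@]1(C)CO1 | intermediate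
24 | (4R)-4-benzyl-3-propanoyl-1,3-oxazolidin-2-one | CCC(=O)N1[C@H](Cc2ccccc2)COC1=O | starting material
25 | (Z)-dibutylboron enolate of 24 | C/C=C(\OB(CCCC)CCCC)N1[C@H](Cc2ccccc2)COC1=O | intermediate
26 | (2R,3S)-syn-aldol imide | O=C1OC[C@@H](Cc2ccccc2)N1C(=O)[C@H](C)[C@@H](O)CC[C@]3(C)CO3 | intermediate
27 | (2S,3S)-2-methyl-5-[(2R)-2-methyloxiran-2-yl]pentane-1,3-diol | OC[C@H](C)[C@@H](O)CC[C@]1(C)CO1 | intermediate
28 | primary TBDPS ether of 27 | CC(C)(C)[Si](OC[C@H](C)[C@@H](O)CC[C@]1(C)CO1)(c1ccccc1)c1ccccc1 | intermediate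
29 | secondary mesylate of 28 | CC(C)(C)[Si](OC[C@H](C)[C@@H](OS(C)(=O)=O)CC[C@]1(C)CO1)(c1ccccc1)c1ccccc1 | intermediate
30 | tertiary hydroperoxide / primary alcohol / secondary mesylate | CC(C)(C)[Si](OC[C@H](C)[C@@H](OS(C)(=O)=O)CC[C@@](C)(CO)OO)(c1ccccc1)c1ccccc1 | intermediate
31 | [(3S,6R)-6-{(2S)-1-(TBDPS-oxy)propan-2-yl}-3-methyl-1,2-dioxan-3-yl]methanol | OC[C@]1(C)CC[C@H]([C@@H](C)CO[Si](c2ccccc2)(c2ccccc2)C(C)(C)C)OO1 | intermediate
32 | (3S,6R)-6-{(2S)-1-(TBDPS-oxy)propan-2-yl}-3-methyl-1,2-dioxane-3-carbaldehyde | O=C[C@]1(C)CC[C@H]([C@@H](C)CO[Si](c2ccccc2)(c2ccccc2)C(C)(C)C)OO1 | intermediate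
33 | ylide of 18 | CC1=C[C@H]2CC(C)=C(C=P(c3ccccc3)(c3ccccc3)c3ccccc3)C(C)(C)[C@H]2CC1 | intermediate
34 | bicyclic dienyl dioxane (E drawn) | CC1=C[C@H]2CC(C)=C(/C=C/[C@]3(C)CC[C@H]([C@@H](C)CO[Si](c4ccccc4)(c4ccccc4)C(C)(C)C)OO3)C(C)(C)[C@H]2CC1 | intermediate
35 | saturated-bridge TBDPS ether | CC1=C[C@H]2CC(C)=C(CC[C@]3(C)CC[C@H]([C@@H](C)CO[Si](c4ccccc4)(c4ccccc4)C(C)(C)C)OO3)C(C)(C)[C@H]2CC1 | intermediate
36 | primary alcohol | CC1=C[C@H]2CC(C)=C(CC[C@]3(C)CC[C@H]([C@@H](C)CO)OO3)C(C)(C)[C@H]2CC1 | intermediate
37 | target acid | CC1=C[C@H]2CC(C)=C(CC[C@]3(C)CC[C@H]([C@@H](C)C(=O)O)OO3)C(C)(C)[C@H]2CC1 | target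

**Step count**

Total step count: 27.

Longest linear sequence: 14 steps (5 → 37 through steps 4–13 and 24–27). The dioxane branch 19 → 37 through steps 14–27 is equally long.

**Steps most likely to fail**

**Step 10.** The dienophile is unactivated and its C8a terminus is neopentyl. The temperature needed may therefore let ionisation of the bis-allylic C4–O bond (methyl shift to an arene) or diene polymerisation outrun the cycloaddition.

The fallback sets out from 9 and comes back at 17. It gives up the tether and activates the dienophile instead.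
- Tiglaldehyde is silylated (TBSOTf, Et3N) to (1E)-1-(tert-butyldimethylsilyloxy)-2-methylbuta-1,3-diene F1.
- F1 is combined with dienone 9 in an intermolecular, endo-selective Diels–Alder reaction under a chiral oxazaborolidinium triflimide catalyst. The C4 carbonyl polarises C4a=C8a and the 1-oxygen substituent directs "ortho", so C8–C8a and C4a–C5 are again formed and ring A is closed, giving the cis-fused silyloxy enone F2.
- Fluoride gives the C5 allylic alcohol F3.
- Mitsunobu displacement with 2-nitrobenzenesulfonylhydrazide, then loss of sulfinate and N2 from the allylic diazene (retro-ene), moves the alkene to C5=C6 and gives the C4 enone F4.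
- Luche reduction gives 15 and/or its C4 epimer F5. Both pass through the conditions of step 12 to 17, because the carbinol centre is erased there.

**Step 21.** A carbocation-like opening may erode the configuration at the tertiary carbon. Attack at the CH2 terminus or fragmentation of the β-hydroxy hydroperoxide may also compete.

The fallback sets out from 29 and comes back at 31. It inverts the order of the two C–O bond formations.
- The secondary mesylate is displaced first, with inversion, by the caesium salt of 2-methoxyprop-2-yl hydroperoxide (CsOH, DMF). This gives the epoxy peroxyketal F6.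
- Mild aqueous acid releases the secondary hydroperoxide F7.
- Under camphorsulfonic acid catalysis F7 opens the epoxide intramolecularly, 6-exo at the tertiary carbon and anti to the oxirane oxygen, to give 31.

**Step 25.** Hydrogen transfer to an alkene flanked by a quaternary carbon and a hindered ring may be slow. Reduction of the ring A alkene or decay of the peroxide could then set in on long exposure.

The fallback sets out from 34 and comes back at 35. It replaces concerted H2 transfer by ionic hydrogenation (Et3SiH, CF3CO2H, CH2Cl2, −40 °C). Protonation of the conjugated diene at the carbon next to the dioxane gives the allyl cation shared by the exocyclic carbon and C3. Hydride is then taken up at the less hindered exocyclic terminus, which restores the tetrasubstituted C2=C3 alkene. No new compound is involved.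

**Further compounds**

F1 | step 10 | (1E)-1-(tert-butyldimethylsilyloxy)-2-methylbuta-1,3-diene | C=C/C(C)=C/O[Si](C)(C)C(C)(C)C
F2 | step 10 | cis-fused endo Diels–Alder adduct (C4 ketone, C5 silyl ether, C6=C7) | CC1=CC[C@@H]2C(C)(C)C(COC(=O)C(C)(C)C)=C(C)C(=O)[C@@H]2[C@@H]1O[Si](C)(C)C(C)(C)C
F3 | step 10 | C5 allylic alcohol from F2 | CC1=CC[C@@H]2C(C)(C)C(COC(=O)C(C)(C)C)=C(C)C(=O)[C@@H]2[C@@H]1O
F4 | step 10 | C4 enone with C5=C6 alkene | CC1=C[C@H]2C(=O)C(C)=C(COC(=O)C(C)(C)C)C(C)(C)[C@H]2CC1
F5 | step 10 | C4 epimer of 15 | CC1=C[C@H]2[C@H](O)C(C)=C(COC(=O)C(C)(C)C)C(C)(C)[C@H]2CC1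
F6 | step 21 | epoxy 2-methoxyprop-2-yl peroxide (secondary carbon inverted) | CC(C)(C)[Si](OC[C@H](C)[C@H](OOC(C)(C)OC)CC[C@]1(C)CO1)(c1ccccc1)c1ccccc1
F7 | step 21 | epoxy secondary hydroperoxide | CC(C)(C)[Si](OC[C@H](C)[C@H](OO)CC[C@]1(C)CO1)(c1ccccc1)c1ccccc1
F0 | step 25 | none | none
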